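The runs were computed with made-up constants; scatter was added.

Sunday's electrophile cannot be following a second-order law that spends one nucleophile per electrophile reacted, and the readings show it.

in all of them: electrophile 0.10 M
- Sunday's: nucleophile 0.14 M; run made earlier
- Tuesday's: nucleophile 0.35 M; run made earlier
- east: nucleophile 0.250 M; time 5.0 h
- north-east: nucleophile 0.170 M; time 5.0 h
- south-west: nucleophile 0.110 M; time 5.0 h

| run | time / h | electrophile / % | target / % |
|---|---|---|---|
| Sunday's | 0.417 | 70.2 | 28.6 |
| Sunday's | 0.833 | 59.5 | 38.8 |
| Sunday's | 1.33 | 52.9 | 41.9 |
| Sunday's | 2.50 | 46.2 | 44.6 |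
| Sunday's | 5.00 | 39.8 | 40.5 |
| Tuesday's | 1.00 | 29.6 | 66.2 |
| Tuesday's | 2.00 | 19.5 | 68.7 |
| Tuesday's | 3.00 | 14.6 | 66.3 |
| Tuesday's | 4.00 | 13.7 | 62.6 |
| Tuesday's | 5.00 | 11.6 | 59.3 |

(standard deviation of a reading: 0.5 percentage points)



- part of the electrophile that has reacted at the end, east
- part of the electrophile that has reacted at the end, north-east
- part of the electrophile that has reacted at the end, south-west
- what raising the concentration of nucleophile from its lowest to its highest value here does to the part of the electrophile that has reacted (changes below 5 percentage points count as none) (it falls / no change / it rises)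

I test this with the integrated second-order rate law. My clock θ is the natural log of the fraction of nucleophile left over the fraction of electrophile left, divided by the difference of the charges, counting one nucleophile per electrophile reacted. A clean second-order flask has θ growing in a straight line with time. Sunday's θ reads 5.67 L mol⁻¹ at 1.33 h and 8.98 L mol⁻¹ at 5.00 h, and this end value of the clock is what I carry. Its slope falls from 6.86 L mol⁻¹ h⁻¹ over the first reading to 0.903 L mol⁻¹ h⁻¹ over the last stretch. Tuesday's θ ends at 7.45 L mol⁻¹.

Drawing a straight line through the two end values against the nucleophile charge, I read 8.18 L mol⁻¹ for east, 8.76 L mol⁻¹ for north-east and 9.20 L mol⁻¹ for south-west. Inverting the law, I commit to 80.1%, 67.3% and 51.5%. South-west looks nearly like Sunday, and its clock is close to Sunday's. Yet my figure for south-west stands lower than Sunday's 60.2%, because its excess of nucleophile, 0.0100 M, is smaller than Sunday's 0.0400 M, and in this reckoning a similar θ buys less conversion on a smaller excess.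

The forecast gives 80%, 67% and 52% of the electrophile reacted; of the reacted part, from the lowest nucleophile charge to the highest, its answer is it rises, and it says “Conversion rises with nucleophile”.

The flasks give 79.9%, 66.9% and 51.6% of the electrophile reacted; of the reacted part, from the lowest nucleophile charge to the highest, the answer is it rises, by 28 percentage points.

    electrophile + nucleophile → acid set free + target (k = 9.30 L mol⁻¹ h⁻¹)
    nucleophile + acid set free ⇌ protonated nucleophile, settled at all times (K = 540 L mol⁻¹)
    target → over-reaction product (k = 0.0980 h⁻¹)
    2 nucleophile → homo dimer (k = 3.30 L mol⁻¹ h⁻¹)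

South-west's result reads back as θ = 9.26 L mol⁻¹, beside Sunday's 8.98 L mol⁻¹. At the end, south-west holds 3.2% of its nucleophile free against 48% of its electrophile, with 0.0338 M protonated nucleophile and 0.0105 M homo dimer beside them. Its neighbour is the same flask stopped at 80 min, the time of Sunday's 5.67 L mol⁻¹. That θ on south-west's charges gives 39.1%, and the neighbour stands at 39.7% reacted.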